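Dictyol numbering is used (ring fusion C1/C5, carbinols C6 and C9, side chain from C11). Everything rests on the C7–C11 bond. The 1,4-relationship between the C6 oxygen and C9 on the seven-membered ring is stored in a temporary γ-butenolide ring (O–C6–C7=C8–C9=O) attached to the cyclopentene. Michael addition of the regiodefined (Z)-lithium enolate of the complete side-chain ketone to this butenolide joins the halves and sets C7 (anti to the C6 substituent) and C11 in one operation. The lactone carbonyl later acylates a C10 vinyllithium, which closes the seven-membered ring and frees the C6 hydroxyl.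

Key step: step 11

Remark: numbering is C1–C5 cyclopentene (C3=C4, methyl on C4), C5–C10 plus C1 seven-membered ring (methylidene on C10), C11 (methyl), C12 (OAc), C13–C16; both enantiomers of silyloxy enone 5 are assumed to be commercial.

Step 1
Reactants: 1 4-bromo-2-methylbut-1-ene; 2 N-methoxy-N-methylprop-2-enamide
Product: 4 6-methylhepta-1,6-dien-3-one, via Grignard reagent 3 (not isolated)
Conditions: Mg, THF, rt; then 2, THF, −20 °C; quench into cold 1 M HCl
Reagents that add atoms: none
Why: Acyl substitution of the Weinreb amide by the homoallylic Grignard reagent should stop at the chelated tetrahedral intermediate, so the vinyl ketone is released only on acidic quench (Weinreb ketone synthesis) and no stereocentre is formed.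

Step 2
Reactants: 5 (S)-4-[(tert-butyldimethylsilyl)oxy]cyclopent-2-en-1-one; 6 (1-bromoethenyl)trimethylsilane
Product: 9 (S)-4-[1-(trimethylsilyl)ethenyl]cyclopent-2-en-1-one, via Grignard reagent 7 (not isolated), via adduct ketone 8 (not isolated)
Conditions: 6, Mg, THF; CuI (10 mol %), 5, THF, −78 °C; NH4Cl; then DBU, CH2Cl2, 0 °C
Reagents that add atoms: none
Why: Copper-catalysed 1,4-addition of the α-silylvinyl Grignard reagent should occur anti to the silyloxy group and E1cB loss of silanol then regenerates an enone, so the future C1 is set by the stereocentre of 5 (conjugate addition–β-elimination).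

Step 3
Reactants: 9 (S)-4-[1-(trimethylsilyl)ethenyl]cyclopent-2-en-1-one
Product: 11 (S)-4-(1-bromoethenyl)cyclopent-2-en-1-one, via dibromide 10 (not isolated)
Conditions: Br2 (1.0 equiv), CH2Cl2, −78 °C; then TBAF/AcOH, THF, −78 → 0 °C
Reagents that add atoms: bromine, BrBr
Why: Bromine should add to the electron-rich vinylsilane faster than to the enone and fluoride-induced anti-elimination of the β-bromosilane then gives the 2-bromoalkene (bromodesilylation) without touching C1.

Step 4
Reactants: 11 (S)-4-(1-bromoethenyl)cyclopent-2-en-1-one; 12 prop-2-enal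
Product: 14 (4R,5R)-4-(1-bromoethenyl)-5-[(1R)-1-hydroxyprop-2-en-1-yl]cyclopent-2-en-1-one, via lithium dienolate 13 (not isolated)
Conditions: LDA, THF, −78 °C; 12, −78 °C, 10 min; NH4Cl
Reagents that add atoms: none
Why: Kinetic deprotonation should give the cross-conjugated α′-enolate, which adds 1,2 to acrolein on the face anti to the C1 substituent through a Zimmerman–Traxler chair of the ring-locked (E)-enolate, setting C5 trans to C1 and C6 anti to C5 (lithium aldol reaction).

Step 5
Reactants: 14 (4R,5R)-4-(1-bromoethenyl)-5-[(1R)-1-hydroxyprop-2-en-1-yl]cyclopent-2-en-1-one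
Product: 15 (4R,5R)-4-(1-bromoethenyl)-5-[(1R)-1-[(tert-butyldimethylsilyl)oxy]prop-2-en-1-yl]cyclopent-2-en-1-one
Conditions: TBSOTf, 2,6-lutidine, CH2Cl2, −78 → 0 °C
Reagents that add atoms: tert-butyldimethylsilyl trifluoromethanesulfonate, CC(C)(C)[Si](C)(C)OS(=O)(=O)C(F)(F)F
Why: Silylation of the aldol hydroxyl with the silyl triflate should block retro-aldol and O-sulfonylation at C6 in the next steps (silyl ether protection).

Step 6
Reactants: 15 (4R,5R)-4-(1-bromoethenyl)-5-[(1R)-1-[(tert-butyldimethylsilyl)oxy]prop-2-en-1-yl]cyclopent-2-en-1-one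
Product: 17 (4R,5R)-4-(1-bromoethenyl)-5-[(1R)-1-[(tert-butyldimethylsilyl)oxy]prop-2-en-1-yl]cyclopent-1-en-1-yl trifluoromethanesulfonate, via lithium enolate 16 (not isolated)
Conditions: L-Selectride (1.05 equiv), THF, −78 °C; then PhNTf2, −78 → 0 °C; NH4Cl
Reagents that add atoms: N-phenylbis(trifluoromethanesulfonimide), O=S(=O)(N(c1ccccc1)S(=O)(=O)C(F)(F)F)C(F)(F)F
Why: Conjugate hydride addition to the unsubstituted β-carbon should give the C3–C4 enolate regiospecifically and O-sulfonylation fixes it as the enol triflate (conjugate reduction–enolate trapping), with C5 untouched.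

Step 7
Reactants: 17 (4R,5R)-4-(1-bromoethenyl)-5-[(1R)-1-[(tert-butyldimethylsilyl)oxy]prop-2-en-1-yl]cyclopent-1-en-1-yl trifluoromethanesulfonate
Product: 18 {[(1R)-1-[(1S,5R)-5-(1-bromoethenyl)-2-methylcyclopent-2-en-1-yl]prop-2-en-1-yl]oxy}(tert-butyl)dimethylsilane
Conditions: Me2CuLi (3 equiv), THF, −20 °C
Reagents that add atoms: lithium dimethylcuprate, [Li+].C[Cu-]C
Why: Substitution of the alkenyl triflate by the cuprate should be much faster at low temperature than that of the hindered 2-bromoalkene, which installs the C4 methyl group and fixes the C3=C4 double bond (cuprate–enol triflate coupling).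

Step 8
Reactants: 18 {[(1R)-1-[(1S,5R)-5-(1-bromoethenyl)-2-methylcyclopent-2-en-1-yl]prop-2-en-1-yl]oxy}(tert-butyl)dimethylsilane
Product: 19 (1R)-1-[(1S,5R)-5-(1-bromoethenyl)-2-methylcyclopent-2-en-1-yl]prop-2-en-1-ol
Conditions: TBAF, THF, 0 °C → rt
Reagents that add atoms: none
Why: Fluoride should cleave the silyl ether without affecting the bromoalkene or the other alkenes (desilylation).

Step 9
Reactants: 19 (1R)-1-[(1S,5R)-5-(1-bromoethenyl)-2-methylcyclopent-2-en-1-yl]prop-2-en-1-ol
Product: 20 (1R)-1-[(1S,5R)-5-(1-bromoethenyl)-2-methylcyclopent-2-en-1-yl]prop-2-en-1-yl prop-2-enoate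
Conditions: acryloyl chloride, iPr2NEt, DMAP (cat.), CH2Cl2, −20 → 0 °C
Reagents that add atoms: acryloyl chloride, C=CC(=O)Cl
Why: O-Acylation of the secondary allylic alcohol by the acid chloride should give the acrylate with retention at C6 (esterification).

Step 10
Reactants: 20 (1R)-1-[(1S,5R)-5-(1-bromoethenyl)-2-methylcyclopent-2-en-1-yl]prop-2-en-1-yl prop-2-enoate
Product: 21 (5R)-5-[(1S,5R)-5-(1-bromoethenyl)-2-methylcyclopent-2-en-1-yl]furan-2(5H)-one
Conditions: Grubbs II catalyst (5 mol %), toluene (2 mM), 80 °C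
Reagents that add atoms: none
Why: Ring-closing metathesis between the acrylate and the adjacent vinyl group should form the five-membered unsaturated lactone with loss of ethene, because the bromoalkene and the trisubstituted ring alkene are poor metathesis partners.

Step 11
Reactants: 21 (5R)-5-[(1S,5R)-5-(1-bromoethenyl)-2-methylcyclopent-2-en-1-yl]furan-2(5H)-one; 4 6-methylhepta-1,6-dien-3-one
Product: 24 (4S,5R)-5-[(1S,5R)-5-(1-bromoethenyl)-2-methylcyclopent-2-en-1-yl]-4-[(2S)-6-methyl-3-oxohept-6-en-2-yl]oxolan-2-one, via lithium (Z)-enolate 22 (not isolated), via lactone enolate 23 (not isolated)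
Conditions: L-Selectride (1.0 equiv), THF, −78 °C, 4 added dropwise; then 21, THF, −78 °C; NH4Cl at −78 °C
Reagents that add atoms: none
Why: The regiodefined (Z)-lithium enolate 22, formed by 1,4-hydride addition to the s-cis vinyl ketone, adds in a Michael fashion to C7 of the butenolide and the resulting lactone enolate 23 is protonated on work-up; the closest known reaction type is the trans-selective conjugate addition of lithium enolates to γ-substituted butenolides. No ring is closed in this step; the temporary lactone ring (O–C6–C7–C8–C9) is kept and is opened in step 13. C7 is controlled by the C6 stereocentre, because the enolate should attack the flat lactone on the face anti to the bulky cyclopentenyl group, which places C11 trans to C5 on the lactone and therefore cis to the C6 oxygen in the final seven-membered ring. C11 is controlled by the (Z)-geometry of the enolate in an open synclinal transition state (the s-trans acceptor allows no chelate), with the enolate oxygen over the lactone carbonyl and the C13 chain pointing away, which should give the (7S,11S) arrangement. The step needs 1,4- over 1,2-addition and C–C bond formation faster than deprotonation at C6–H, which the cold lithium enolate, the unhindered β-carbon and the immediate low-temperature quench should secure, and the quench also guards C11 against epimerisation.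

Step 12
Reactants: 24 (4S,5R)-5-[(1S,5R)-5-(1-bromoethenyl)-2-methylcyclopent-2-en-1-yl]-4-[(2S)-6-methyl-3-oxohept-6-en-2-yl]oxolan-2-one
Product: 25 (4S,5R)-5-[(1S,5R)-5-(1-bromoethenyl)-2-methylcyclopent-2-en-1-yl]-4-[(2S,3S)-3-hydroxy-6-methylhept-6-en-2-yl]oxolan-2-one
Conditions: (R)-2-methyl-CBS-oxazaborolidine (20 mol %), catecholborane (2 equiv), toluene, −78 °C; MeOH, then aqueous NaHCO3
Reagents that add atoms: none
Why: The oxazaborolidine-bound borane should deliver hydride to the ketone face that treats the branched C11 side as the large group, giving the (12S)-alcohol against the Felkin preference while lactone, bromoalkene and alkenes stay intact (CBS reduction).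

Step 13
Reactants: 25 (4S,5R)-5-[(1S,5R)-5-(1-bromoethenyl)-2-methylcyclopent-2-en-1-yl]-4-[(2S,3S)-3-hydroxy-6-methylhept-6-en-2-yl]oxolan-2-one
Product: 27 (1R,5S,6R,7S,11S,12S)-6,12-dihydroxy-10-methylidene-9-oxo trans-fused hydroazulene (dictyol numbering), via dilithio species 26 (not isolated)
Conditions: t-BuLi (3.1 equiv), THF/Et2O, −78 → −40 °C; NH4Cl at −78 °C
Reagents that add atoms: none
Why: Bromine–lithium exchange should outrun addition of the alkyllithium to the lactone, and the C10 vinyllithium then acylates at C9 to give a bridged hemiketal alkoxide that collapses on work-up to the C9 enone and the free C6 hydroxyl (Parham-type anionic cyclisation forming the seven-membered ring).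

Step 14
Reactants: 27 (1R,5S,6R,7S,11S,12S)-6,12-dihydroxy-10-methylidene-9-oxo trans-fused hydroazulene
Product: 28 12-O-acetate of 27
Conditions: Ac2O (1.2 equiv), pyridine, DMAP (5 mol %), CH2Cl2, −20 °C
Reagents that add atoms: acetic anhydride, CC(=O)OC(C)=O
Why: The acyclic C12 hydroxyl should be acylated much faster than the C6 hydroxyl, which is flanked by two ring methines and can hide as the C9 hemiketal (site-selective acetylation).

Step 15
Reactants: 28 12-O-acetate of 27
Product: 29 CNP0327794.2
Conditions: (S)-2-methyl-CBS-oxazaborolidine (30 mol %), catecholborane (2.5 equiv), toluene, −78 °C; MeOH, then aqueous NaHCO3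
Reagents that add atoms: none
Why: Reagent-controlled 1,2-reduction of the enone, with the alkenyl carbon C10 as the large group, should give the (9R)-allylic alcohol and leave the acetate untouched (CBS reduction).

Compound list
1 | 4-bromo-2-methylbut-1-ene | C=C(C)CCBr | starting material
2 | N-methoxy-N-methylprop-2-enamide | C=CC(=O)N(C)OC | starting material
3 | (3-methylbut-3-en-1-yl)magnesium bromide | C=C(C)CC[Mg]Br | intermediate
4 | 6-methylhepta-1,6-dien-3-one | C=CC(=O)CCC(C)=C | intermediate
5 | (S)-4-[(tert-butyldimethylsilyl)oxy]cyclopent-2-en-1-one | O=C1C=C[C@@H](O[Si](C)(C)C(C)(C)C)C1 | starting material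
6 | (1-bromoethenyl)trimethylsilane | C=C(Br)[Si](C)(C)C | starting material
7 | [1-(trimethylsilyl)ethenyl]magnesium bromide | C=C([Mg]Br)[Si](C)(C)C | intermediate
8 | (3S,4S)-3-[(tert-butyldimethylsilyl)oxy]-4-[1-(trimethylsilyl)ethenyl]cyclopentan-1-one (3,4-trans) | C=C([Si](C)(C)C)[C@@H]1[C@@H](O[Si](C)(C)C(C)(C)C)CC(=O)C1 | intermediate
9 | (S)-4-[1-(trimethylsilyl)ethenyl]cyclopent-2-en-1-one | C=C([Si](C)(C)C)[C@@H]1C=CC(=O)C1 | intermediate
10 | (4S)-4-[1,2-dibromo-1-(trimethylsilyl)ethyl]cyclopent-2-en-1-one (both epimers at the CBr(Si) carbon) | BrCC(Br)([Si](C)(C)C)[C@@H]1C=CC(=O)C1 | intermediate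
11 | (S)-4-(1-bromoethenyl)cyclopent-2-en-1-one | C=C(Br)[C@@H]1C=CC(=O)C1 | intermediate
12 | prop-2-enal (acrolein) | C=CC=O | starting material
13 | lithium cross-conjugated (α′) dienolate of 11 | C=C(Br)[C@@H]1C=CC(O[Li])=C1 | intermediate
14 | (4R,5R)-4-(1-bromoethenyl)-5-[(1R)-1-hydroxyprop-2-en-1-yl]cyclopent-2-en-1-one | C=C(Br)[C@@H]1C=CC(=O)[C@H]1[C@H](O)C=C | intermediate
15 | (4R,5R)-4-(1-bromoethenyl)-5-[(1R)-1-[(tert-butyldimethylsilyl)oxy]prop-2-en-1-yl]cyclopent-2-en-1-one | C=C(Br)[C@@H]1C=CC(=O)[C@H]1[C@H](O[Si](C)(C)C(C)(C)C)C=C | intermediate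
16 | lithium enolate from 1,4-reduction of 15 (C3=C4 enolate) | C=C(Br)[C@@H]1CC=C(O[Li])[C@H]1[C@H](O[Si](C)(C)C(C)(C)C)C=C | intermediate
17 | (4R,5R)-4-(1-bromoethenyl)-5-[(1R)-1-[(tert-butyldimethylsilyl)oxy]prop-2-en-1-yl]cyclopent-1-en-1-yl trifluoromethanesulfonate | C=C(Br)[C@@H]1CC=C(OS(=O)(=O)C(F)(F)F)[C@H]1[C@H](O[Si](C)(C)C(C)(C)C)C=C | intermediate
18 | {[(1R)-1-[(1S,5R)-5-(1-bromoethenyl)-2-methylcyclopent-2-en-1-yl]prop-2-en-1-yl]oxy}(tert-butyl)dimethylsilane | C=C(Br)[C@@H]1CC=C(C)[C@H]1[C@H](O[Si](C)(C)C(C)(C)C)C=C | intermediate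
19 | (1R)-1-[(1S,5R)-5-(1-bromoethenyl)-2-methylcyclopent-2-en-1-yl]prop-2-en-1-ol | C=C(Br)[C@@H]1CC=C(C)[C@H]1[C@H](O)C=C | intermediate
20 | (1R)-1-[(1S,5R)-5-(1-bromoethenyl)-2-methylcyclopent-2-en-1-yl]prop-2-en-1-yl prop-2-enoate | C=C(Br)[C@@H]1CC=C(C)[C@H]1[C@H](OC(=O)C=C)C=C | intermediate
21 | (5R)-5-[(1S,5R)-5-(1-bromoethenyl)-2-methylcyclopent-2-en-1-yl]furan-2(5H)-one | C=C(Br)[C@@H]1CC=C(C)[C@H]1[C@@H]2OC(=O)C=C2 | intermediate
22 | lithium (2Z)-6-methylhepta-2,6-dien-3-olate | C/C=C(\O[Li])CCC(C)=C | intermediate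
23 | lithium enolate of lactone 24 | C=C(Br)[C@@H]1CC=C(C)[C@H]1[C@@H]2OC(O[Li])=C[C@H]2[C@H](C)C(=O)CCC(C)=C | intermediate
24 | (4S,5R)-5-[(1S,5R)-5-(1-bromoethenyl)-2-methylcyclopent-2-en-1-yl]-4-[(2S)-6-methyl-3-oxohept-6-en-2-yl]oxolan-2-one | C=C(Br)[C@@H]1CC=C(C)[C@H]1[C@@H]2OC(=O)C[C@H]2[C@H](C)C(=O)CCC(C)=C | intermediate
25 | (4S,5R)-5-[(1S,5R)-5-(1-bromoethenyl)-2-methylcyclopent-2-en-1-yl]-4-[(2S,3S)-3-hydroxy-6-methylhept-6-en-2-yl]oxolan-2-one | C=C(Br)[C@@H]1CC=C(C)[C@H]1[C@@H]2OC(=O)C[C@H]2[C@H](C)[C@@H](O)CCC(C)=C | intermediate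
26 | dilithiated 25 (C12 lithium alkoxide, C10 vinyllithium) | C=C([Li])[C@@H]1CC=C(C)[C@H]1[C@@H]2OC(=O)C[C@H]2[C@H](C)[C@@H](O[Li])CCC(C)=C | intermediate
27 | (1R,5S,6R,7S,11S,12S)-6,12-dihydroxy-10-methylidene-9-oxo trans-fused hydroazulene (dictyol numbering; C3=C4, C15=C16) | C=C(C)CC[C@H](O)[C@@H](C)[C@@H]1CC(=O)C(=C)[C@@H]2CC=C(C)[C@H]2[C@@H]1O | intermediate
28 | 12-O-acetate of 27 (1R,5S,6R,7S,11S,12S) | C=C(C)CC[C@H](OC(C)=O)[C@@H](C)[C@@H]1CC(=O)C(=C)[C@@H]2CC=C(C)[C@H]2[C@@H]1O | intermediate
29 | CNP0327794.2, (1R,5S,6R,7S,9R,11S,12S)-12-acetoxy-6,9-diol (dictyol numbering) | C=C(C)CC[C@H](OC(C)=O)[C@@H](C)[C@@H]1C[C@@H](O)C(=C)[C@@H]2CC=C(C)[C@H]2[C@@H]1O | target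

Total step count: 15. Longest linear sequence: 14 steps (steps 2–15, from 5).

Steps most likely to fail

Step 11. Proton transfer from C6–H of the butenolide to the basic enolate may compete with C–C bond formation and erode the C6 configuration, or the simple diastereoselection at C11 may be low. The fallback sets out from 4 and 21 and returns at 24. Ketone 4 is reduced with L-Selectride and the enolate is trapped with chlorotrimethylsilane to give (2Z)-trimethyl[(6-methylhepta-2,6-dien-3-yl)oxy]silane F1. A Lewis-acid-promoted Mukaiyama–Michael addition of F1 to 21 (SnCl4 or catalytic TBSOTf, CH2Cl2, −78 °C, aqueous acid work-up) then runs under non-basic conditions through an open transition state and should give 24.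

Step 13. The vinyllithium may deprotonate the lactone α-position instead of adding to the carbonyl, or tert-butyllithium may attack the lactone before the exchange is complete. The fallback sets out from 25 and returns at 27. DIBAL-H (CH2Cl2, −78 °C) reduces 25 to the lactol F2. An intramolecular Nozaki–Hiyama–Kishi reaction of the bromoalkene with the open hydroxy aldehyde form (CrCl2, catalytic NiCl2, DMSO/THF) closes the seven-membered ring to the C9-epimeric 6,9,12-triol F3. Selective oxidation of the allylic C9 hydroxyl with MnO2 then gives 27.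

Step 12. Facial selectivity may be poor because the catalyst has to override the Felkin preference of the α-branched ketone. The fallback sets out from 24 and returns at 25. L-Selectride (THF, −78 °C) should give the Felkin product, the (12R)-alcohol F4. Mitsunobu inversion with 4-nitrobenzoic acid (PPh3, DIAD) gives the (12S)-4-nitrobenzoate F5, and methanolysis (K2CO3, MeOH, then mild acid to re-close the lactone) gives 25.

Further compounds
F1 | step 11 | (2Z)-trimethyl[(6-methylhepta-2,6-dien-3-yl)oxy]silane | C/C=C(\O[Si](C)(C)C)CCC(C)=C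
F2 | step 13 | lactol of 25 (oxolan-2-ol, both anomers) | C=C(Br)[C@@H]1CC=C(C)[C@H]1[C@@H]2OC(O)C[C@H]2[C@H](C)[C@@H](O)CCC(C)=C
F3 | step 13 | 6,9,12-triol corresponding to 27 (both C9 epimers) | C=C(C)CC[C@H](O)[C@@H](C)[C@@H]1CC(O)C(=C)[C@@H]2CC=C(C)[C@H]2[C@@H]1O
F4 | step 12 | (12R)-epimer of 25 | C=C(Br)[C@@H]1CC=C(C)[C@H]1[C@@H]2OC(=O)C[C@H]2[C@H](C)[C@H](O)CCC(C)=C
F5 | step 12 | (12S)-4-nitrobenzoate of 25 | C=C(Br)[C@@H]1CC=C(C)[C@H]1[C@@H]2OC(=O)C[C@H]2[C@H](C)[C@@H](OC(=O)c1ccc(cc1)[N+](=O)[O-])CCC(C)=C
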